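**Plan**

- The target is read as (+)-gallocatechin-(4α→8)-(+)-catechin-(4β→8)-(−)-catechin: upper unit 2R,3S,4S (3,4-trans), middle unit 2R,3S,4S (3,4-cis), terminal unit 2S,3R.
- The retrosynthesis cuts, in this order: the upper interflavan bond C4(upper)–C8(middle); the O1–C2 and C3–C4 bonds of ring C of the terminal unit, both in one oxa-[4+2] event; the C4(middle)–aryl bond to a phloroglucinol-derived phenol. The middle C3 carbinol is traced back to epicatechin through a ketone.
- Enabling feature: in the terminal unit O1–C8a–C4a–C4 is a phenol oxygen and a benzylic CH2 ortho to each other on the 5,7-dioxygenated ring A, a latent ortho-quinone methide. C2–C3 is a trans 2-aryl-1-oxyethene whose 3,4-dioxygenated ring B makes C3 the nucleophilic and C2 the cation-stabilising carbon.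
- Forward: an epicatechin C4 cation is joined to 3,5-bis(benzyloxy)phenol (future ring A of the terminal unit), followed by ortho-formylation and oxidation/reduction (C3 inversion, CHO to CH2OH). Ring C of the terminal unit is then annulated with an E enol acetate; acetylation, coupling with a bromine-capped gallocatechin C4 electrophile, deacetylation and hydrogenolysis finish the route.
- Stereochemistry: chiral pool for C2 of the upper and middle units and C3 of the upper unit. Substrate control sets middle C4 (trans attack on the epicatechin cation), middle C3 (axial hydride anti to the 4β-aryl group) and upper C4 (acetoxy participation). Catalyst control plus alkene geometry set C3 and C2 of the terminal unit.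

Key step: step 10

Remarks on the chemistry:
- α and β are used as in flavan-3-ol nomenclature: the 2-aryl group of a 2R unit is α, the 3-OH is α in epicatechin and β in catechin.
- The antipode of the acid in step 10 that gives the 2S,3R ring is fixed in a first screen; both antipodes are available, so the sense of induction is a matter of catalyst, not of route.
- Assumption: the C4 ethers 19 and 20 are written as the 4β epimers; this centre is erased on ionisation in step 16.

Step 1
Reactants: 1 (−)-epicatechin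
Product: 2 5,7,3',4'-tetra-O-benzyl-(−)-epicatechin (3-OH free)
Conditions: BnBr (4.2 equiv), K2CO3, DMF, 0 °C → rt
Reagents that add atoms: benzyl bromide, BrCc1ccccc1
Why: Williamson etherification; the four phenols are alkylated under carbonate conditions while the secondary alcohol stays free, and no stereocentre is touched.

Step 2
Reactants: 2 5,7,3',4'-tetra-O-benzyl-(−)-epicatechin
Product: 3 4β-(2-ethoxyethoxy)-5,7,3',4'-tetra-O-benzyl-(−)-epicatechin
Conditions: DDQ (2 equiv), 2-ethoxyethanol, CH2Cl2, rt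
Reagents that add atoms: 2-ethoxyethanol, CCOCCO
Why: DDQ benzylic oxidation at C4 (hydride abstraction assisted by the ring A ethers) gives a cation that the alcohol should trap trans to the axial 3α-OH, which sets the new C4 centre as 4β.

Step 3
Reactants: 3 4β-(2-ethoxyethoxy)-5,7,3',4'-tetra-O-benzyl-(−)-epicatechin; 4 3,5-bis(benzyloxy)phenol (3 equiv)
Product: 5 4β-[2-hydroxy-4,6-bis(benzyloxy)phenyl]-5,7,3',4'-tetra-O-benzyl-(−)-epicatechin (3α-OH, 3,4-trans)
Conditions: TMSOTf (0.2 equiv), CH2Cl2, −78 → −40 °C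
Reagents that add atoms: none
Why: Lewis-acid Friedel–Crafts alkylation by the flavan-4-yl cation; the arene should enter trans to the 3α-OH (4β, as is general for epicatechin-derived cations) and at the carbon flanked by OH and one OBn rather than the one flanked by two OBn, by the same steric rule that directs such cations to C8 and not C6 of benzylated flavans.

Step 4
Reactants: 5 4β-[2-hydroxy-4,6-bis(benzyloxy)phenyl]-5,7,3',4'-tetra-O-benzyl-(−)-epicatechin
Product: 6 4β-[3-formyl-2-hydroxy-4,6-bis(benzyloxy)phenyl]-5,7,3',4'-tetra-O-benzyl-(−)-epicatechin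
Conditions: MgCl2, Et3N, paraformaldehyde, MeCN, reflux
Reagents that add atoms: paraformaldehyde (formaldehyde), C=O
Why: magnesium-phenoxide-mediated ortho-formylation (Casnati–Skattebøl) is specific for the position ortho to a free phenol, and the single open ortho position is the one that becomes C4a of the terminal unit, so the new carbon is the future C4.

Step 5
Reactants: 6 4β-[3-formyl-2-hydroxy-4,6-bis(benzyloxy)phenyl]-5,7,3',4'-tetra-O-benzyl-(−)-epicatechin
Product: 7 5,7-bis(benzyloxy)-2α-[3,4-bis(benzyloxy)phenyl]-4β-[3-formyl-2-hydroxy-4,6-bis(benzyloxy)phenyl]chroman-3-one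
Conditions: Dess–Martin periodinane, CH2Cl2, 0 °C → rt
Reagents that add atoms: none
Why: Dess–Martin oxidation of the hindered secondary alcohol under base-free conditions, so that C2 and C4 next to the new ketone should keep their configuration; the phenol is chelated to the aldehyde and has both ortho positions occupied.

Step 6
Reactants: 7 5,7-bis(benzyloxy)-2α-[3,4-bis(benzyloxy)phenyl]-4β-[3-formyl-2-hydroxy-4,6-bis(benzyloxy)phenyl]chroman-3-one
Product: 8 4β-[2-hydroxy-3-(hydroxymethyl)-4,6-bis(benzyloxy)phenyl]-5,7,3',4'-tetra-O-benzyl-(+)-catechin (2α-aryl, 3β-OH, 4β-aryl; 2,3-trans-3,4-cis)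
Conditions: NaBH4 (excess), CeCl3·7H2O, MeOH/THF, −40 → 0 °C; pH 7 work-up, used at once
Reagents that add atoms: none
Why: Luche-type borohydride reduction of both carbonyl groups; at C3 hydride should add axially from the α face, anti to the quasi-axial 4β-aryl group, giving the equatorial 3β-alcohol, while methanol and CeCl3 keep hydride delivery intermolecular.

Step 7
Reactants: 9 3,4-bis(benzyloxy)benzaldehyde
Product: 10 (E)-2-[3,4-bis(benzyloxy)phenyl]ethenylboronic acid pinacol ester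
Conditions: bis[(pinacolato)boryl]methane, lithium 2,2,6,6-tetramethylpiperidide (LiTMP), THF, −78 °C → rt
Reagents that add atoms: bis[(pinacolato)boryl]methane, CC1(C)OB(CB2OC(C)(C)C(C)(C)O2)OC1(C)C
Why: boron–Wittig olefination; the lithiated geminal bis(boronate) adds to the aldehyde and syn B–O elimination should give the E alkenylboronate.

Step 8
Reactants: 10 (E)-2-[3,4-bis(benzyloxy)phenyl]ethenylboronic acid pinacol ester
Product: 11 potassium (E)-{2-[3,4-bis(benzyloxy)phenyl]ethenyl}trifluoroborate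
Conditions: KHF2, MeOH/H2O, rt
Reagents that add atoms: potassium hydrogen difluoride, F.[F-].[K+]
Why: standard conversion of a pinacol boronate into the trifluoroborate salt, with retention of alkene geometry.

Step 9
Reactants: 11 potassium (E)-{2-[3,4-bis(benzyloxy)phenyl]ethenyl}trifluoroborate
Product: 12 (E)-2-[3,4-bis(benzyloxy)phenyl]ethenyl acetate
Conditions: AcOH (3 equiv), Cu(OAc)2 (10 mol %), DMAP (20 mol %), 4 Å MS, O2 (1 atm), CH2Cl2/MeCN, 40 °C
Reagents that add atoms: acetic acid, CC(=O)O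
Why: copper-catalysed oxidative C–O coupling (Chan–Lam type) of an alkenyltrifluoroborate with a carboxylic acid, which is stereoretentive and should give the E enol ester.

Step 10
Reactants: 8 4β-[2-hydroxy-3-(hydroxymethyl)-4,6-bis(benzyloxy)phenyl]-5,7,3',4'-tetra-O-benzyl-(+)-catechin; 12 (E)-2-[3,4-bis(benzyloxy)phenyl]ethenyl acetate (4 equiv)
Product: 14 5,7,3',4'-tetra-O-benzylcatechin-(4β→8)-(3-O-acetyl-5,7,3',4'-tetra-O-benzyl-ent-catechin) (middle 3β-OH free; terminal unit 2S,3R), via ortho-quinone methide 13 (not isolated)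
Conditions: 3,3'-bis(2,4,6-triisopropylphenyl)-BINOL N-triflylphosphoramide (10 mol %, the enantiomer that delivers the 2S,3R ring), 5 Å MS, PhCF3, 0 °C → rt, slow addition of 8
Reagents that add atoms: none
Why: Proposed new method: the acid ionises the very electron-rich salicyl alcohol, with loss of water, to ortho-quinone methide 13, held by the chiral phosphoramide at its oxygen; the oxygen-bearing alkene carbon of 12 attacks the methylene carbon while the dienone oxygen closes on the benzylic carbon, an inverse-electron-demand oxa-[4+2] cycloaddition that in its stepwise limit passes through a 3,4-dialkoxybenzyl cation bridged as a trans-acetoxonium ion and closes by 6-exo attack of the phenol oxygen. The closest known reaction types are the chiral phosphoric acid and N-triflylphosphoramide catalysed [4+2] cycloadditions of in situ generated ortho-quinone methides with styrenes, enamides and vinyl sulfides, and the thermal cycloaddition of such methides with trans-β-substituted styrenes to 2,3-trans-flavans; new here are the β-acyloxystyrene as dienophile and the unsubstituted methide on a chiral flavanyl-substituted ring. Ring C of the terminal unit is the only ring closed, in the [4+2] mode. C3 is set in the C–C bond-forming event, the two faces of the enol ester being discriminated by the chiral phosphoramide bound to the methide oxygen; C2 follows from C3 because addition across the E alkene is suprafacial and, should the cation live long enough to rotate, closure anti to the participating acetoxy group gives the same diequatorial 2,3-trans ring. The step needs regioselectivity (the 3,4-dibenzyloxyphenyl group stabilises positive charge at C2 far better than an acyloxy group could at C3, so the oxygen-bearing carbon is the nucleophile), site selectivity (only the phenol oxygen next to the interflavan bond is free, the other oxygen flanking the methylene is benzylated, so only the 4→8-type pyran can form) and chemoselectivity over Friedel–Crafts self-alkylation and methide dimerisation (excess 12, low standing concentration of 13, the bulky flavanyl group ortho to the methide oxygen).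

Step 11
Reactants: 14 5,7,3',4'-tetra-O-benzylcatechin-(4β→8)-(3-O-acetyl-5,7,3',4'-tetra-O-benzyl-ent-catechin)
Product: 15 3-O-acetyl-5,7,3',4'-tetra-O-benzylcatechin-(4β→8)-(3-O-acetyl-5,7,3',4'-tetra-O-benzyl-ent-catechin)
Conditions: Ac2O, pyridine, DMAP (cat.), CH2Cl2, rt
Reagents that add atoms: acetic anhydride, CC(=O)OC(C)=O
Why: DMAP-catalysed acetylation of the one remaining secondary alcohol; no stereocentre is touched.

Step 12
Reactants: 16 (+)-gallocatechin
Product: 17 5,7,3',4',5'-penta-O-benzyl-(+)-gallocatechin (3-OH free)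
Conditions: BnBr (5.5 equiv), K2CO3, degassed DMF, argon, −20 °C → rt
Reagents that add atoms: benzyl bromide, BrCc1ccccc1
Why: Williamson etherification of the five phenols with exclusion of oxygen to protect the pyrogallol ring; the secondary alcohol stays free.

Step 13
Reactants: 17 5,7,3',4',5'-penta-O-benzyl-(+)-gallocatechin
Product: 18 8-bromo-5,7,3',4',5'-penta-O-benzyl-(+)-gallocatechin
Conditions: NBS (1.0 equiv), CH2Cl2, −78 °C
Reagents that add atoms: N-bromosuccinimide, BrN1C(=O)CCC1=O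
Why: electrophilic aromatic bromination, which in 5,7-dibenzyloxyflavans goes to C8 (flanked by the ring oxygen and one OBn); the bromine caps the only nucleophilic carbon of the later electrophile.

Step 14
Reactants: 18 8-bromo-5,7,3',4',5'-penta-O-benzyl-(+)-gallocatechin
Product: 19 8-bromo-4β-(2-ethoxyethoxy)-5,7,3',4',5'-penta-O-benzyl-(+)-gallocatechin
Conditions: DDQ (2 equiv), 2-ethoxyethanol, CH2Cl2, rt
Reagents that add atoms: 2-ethoxyethanol, CCOCCO
Why: DDQ benzylic oxidation at C4 with trapping by the alcohol, as in step 2; the configuration of the new C4 centre is of no consequence.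

Step 15
Reactants: 19 8-bromo-4β-(2-ethoxyethoxy)-5,7,3',4',5'-penta-O-benzyl-(+)-gallocatechin
Product: 20 3-O-acetyl-8-bromo-4β-(2-ethoxyethoxy)-5,7,3',4',5'-penta-O-benzyl-(+)-gallocatechin
Conditions: Ac2O, pyridine, DMAP (cat.), CH2Cl2, rt
Reagents that add atoms: acetic anhydride, CC(=O)OC(C)=O
Why: acetylation of the 3-OH installs the participating group for the coupling.

Step 16
Reactants: 15 3-O-acetyl-5,7,3',4'-tetra-O-benzylcatechin-(4β→8)-(3-O-acetyl-5,7,3',4'-tetra-O-benzyl-ent-catechin); 20 3-O-acetyl-8-bromo-4β-(2-ethoxyethoxy)-5,7,3',4',5'-penta-O-benzyl-(+)-gallocatechin (1.1 equiv)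
Product: 21 3-O-acetyl-8-bromo-5,7,3',4',5'-penta-O-benzylgallocatechin-(4α→8)-3-O-acetyl-5,7,3',4'-tetra-O-benzylcatechin-(4β→8)-(3-O-acetyl-5,7,3',4'-tetra-O-benzyl-ent-catechin)
Conditions: TMSOTf (0.3 equiv), CH2Cl2, −78 → −30 °C
Reagents that add atoms: none
Why: Lewis-acid Friedel–Crafts coupling of a flavan-4-yl cation; the 3β-acetoxy group should bridge the β face so that the arene enters trans (new C4 centre 4α), C8 of the middle unit is the only ring A carbon not flanked by two OBn groups, and the bromine cap stops self-condensation of 20 so that near-equimolar amounts suffice.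

Step 17
Reactants: 21 the tri-O-acetyl protected trimer
Product: 22 8-bromo-5,7,3',4',5'-penta-O-benzylgallocatechin-(4α→8)-5,7,3',4'-tetra-O-benzylcatechin-(4β→8)-5,7,3',4'-tetra-O-benzyl-ent-catechin (three free 3-OH groups)
Conditions: NaOMe (cat.), MeOH/THF, rt → 40 °C
Reagents that add atoms: none
Why: Zemplén transesterification removes the three acetates; with all phenols benzylated no centre is base-labile.

Step 18
Reactants: 22 the tridecabenzyl bromo trimer
Product: 23 (+)-gallocatechin-(4α→8)-(+)-catechin-(4β→8)-(−)-catechin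
Conditions: H2 (1 atm), Pd(OH)2/C, NaOAc (1.5 equiv), THF/MeOH/H2O, rt; filtration, lyophilisation
Reagents that add atoms: none
Why: catalytic hydrogenolysis should cleave the thirteen benzyl ethers and the aryl C–Br bond in one operation; acetate buffers the hydrogen bromide so that the acid-labile interflavan bonds and all stereocentres stay intact.

**Compound list**

1 | (−)-epicatechin, (2R,3R) | Oc1cc(O)c2c(c1)O[C@H](c1ccc(O)c(O)c1)[C@H](O)C2 | starting material
2 | 5,7,3',4'-tetra-O-benzyl-(−)-epicatechin | c1ccccc1COc1cc(OCc3ccccc3)c2c(c1)O[C@H](c1ccc(OCc3ccccc3)c(OCc3ccccc3)c1)[C@H](O)C2 | intermediate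
3 | 4β-(2-ethoxyethoxy)-5,7,3',4'-tetra-O-benzyl-(−)-epicatechin (2α-aryl, 3α-OH, 4β-OR) | c1ccccc1COc1cc(OCc3ccccc3)c2c(c1)O[C@H](c1ccc(OCc3ccccc3)c(OCc3ccccc3)c1)[C@H](O)[C@H]2OCCOCC | intermediate
4 | 3,5-bis(benzyloxy)phenol | Oc1cc(OCc2ccccc2)cc(OCc2ccccc2)c1 | starting material
5 | 4β-[2-hydroxy-4,6-bis(benzyloxy)phenyl]-5,7,3',4'-tetra-O-benzyl-(−)-epicatechin (3α-OH, 3,4-trans) | c1ccccc1COc1cc(OCc3ccccc3)c2c(c1)O[C@H](c1ccc(OCc3ccccc3)c(OCc3ccccc3)c1)[C@H](O)[C@H]2c1c(OCc3ccccc3)cc(OCc3ccccc3)cc1O | intermediate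
6 | 4β-[3-formyl-2-hydroxy-4,6-bis(benzyloxy)phenyl]-5,7,3',4'-tetra-O-benzyl-(−)-epicatechin | c1ccccc1COc1cc(OCc3ccccc3)c2c(c1)O[C@H](c1ccc(OCc3ccccc3)c(OCc3ccccc3)c1)[C@H](O)[C@H]2c1c(OCc3ccccc3)cc(OCc3ccccc3)c(C=O)c1O | intermediate
7 | 5,7-bis(benzyloxy)-2α-[3,4-bis(benzyloxy)phenyl]-4β-[3-formyl-2-hydroxy-4,6-bis(benzyloxy)phenyl]chroman-3-one | c1ccccc1COc1cc(OCc3ccccc3)c2c(c1)O[C@H](c1ccc(OCc3ccccc3)c(OCc3ccccc3)c1)C(=O)[C@H]2c1c(OCc3ccccc3)cc(OCc3ccccc3)c(C=O)c1O | intermediate
8 | 4β-[2-hydroxy-3-(hydroxymethyl)-4,6-bis(benzyloxy)phenyl]-5,7,3',4'-tetra-O-benzyl-(+)-catechin (2α-aryl, 3β-OH, 4β-aryl) | c1ccccc1COc1cc(OCc3ccccc3)c2c(c1)O[C@H](c1ccc(OCc3ccccc3)c(OCc3ccccc3)c1)[C@@H](O)[C@H]2c1c(OCc3ccccc3)cc(OCc3ccccc3)c(CO)c1O | intermediate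
9 | 3,4-bis(benzyloxy)benzaldehyde | O=Cc1ccc(OCc2ccccc2)c(OCc2ccccc2)c1 | starting material
10 | (E)-2-[3,4-bis(benzyloxy)phenyl]ethenylboronic acid pinacol ester | CC1(C)OB(/C=C/c2ccc(OCc3ccccc3)c(OCc3ccccc3)c2)OC1(C)C | intermediate
11 | potassium (E)-{2-[3,4-bis(benzyloxy)phenyl]ethenyl}trifluoroborate | [K+].F[B-](F)(F)/C=C/c1ccc(OCc2ccccc2)c(OCc2ccccc2)c1 | intermediate
12 | (E)-2-[3,4-bis(benzyloxy)phenyl]ethenyl acetate | CC(=O)O/C=C/c1ccc(OCc2ccccc2)c(OCc2ccccc2)c1 | intermediate
13 | ortho-quinone methide from 8: 6-methylidenecyclohexa-2,4-dien-1-one carrying the tetra-O-benzylcatechin-4β-yl group at C2 and benzyloxy groups at C3 and C5 | c1ccccc1COc1cc(OCc3ccccc3)c2c(c1)O[C@H](c1ccc(OCc3ccccc3)c(OCc3ccccc3)c1)[C@@H](O)[C@H]2C1=C(OCc3ccccc3)C=C(OCc3ccccc3)C(=C)C1=O | intermediate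
14 | 5,7,3',4'-tetra-O-benzylcatechin-(4β→8)-(3-O-acetyl-5,7,3',4'-tetra-O-benzyl-ent-catechin); middle 3β-OH free, terminal unit 2S,3R | c1ccccc1COc1cc(OCc3ccccc3)c2c(c1)O[C@H](c1ccc(OCc3ccccc3)c(OCc3ccccc3)c1)[C@@H](O)[C@H]2c1c(OCc3ccccc3)cc(OCc3ccccc3)c2c1O[C@@H](c1ccc(OCc3ccccc3)c(OCc3ccccc3)c1)[C@H](OC(C)=O)C2 | intermediate
15 | 3-O-acetyl-5,7,3',4'-tetra-O-benzylcatechin-(4β→8)-(3-O-acetyl-5,7,3',4'-tetra-O-benzyl-ent-catechin) | c1ccccc1COc1cc(OCc3ccccc3)c2c(c1)O[C@H](c1ccc(OCc3ccccc3)c(OCc3ccccc3)c1)[C@@H](OC(C)=O)[C@H]2c1c(OCc3ccccc3)cc(OCc3ccccc3)c2c1O[C@@H](c1ccc(OCc3ccccc3)c(OCc3ccccc3)c1)[C@H](OC(C)=O)C2 | intermediate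
16 | (+)-gallocatechin, (2R,3S) | Oc1cc(O)c2c(c1)O[C@H](c1cc(O)c(O)c(O)c1)[C@@H](O)C2 | starting material
17 | 5,7,3',4',5'-penta-O-benzyl-(+)-gallocatechin | c1ccccc1COc1cc(OCc3ccccc3)c2c(c1)O[C@H](c1cc(OCc3ccccc3)c(OCc3ccccc3)c(OCc3ccccc3)c1)[C@@H](O)C2 | intermediate
18 | 8-bromo-5,7,3',4',5'-penta-O-benzyl-(+)-gallocatechin | c1ccccc1COc1cc(OCc3ccccc3)c2c(c1Br)O[C@H](c1cc(OCc3ccccc3)c(OCc3ccccc3)c(OCc3ccccc3)c1)[C@@H](O)C2 | intermediate
19 | 8-bromo-4β-(2-ethoxyethoxy)-5,7,3',4',5'-penta-O-benzyl-(+)-gallocatechin | c1ccccc1COc1cc(OCc3ccccc3)c2c(c1Br)O[C@H](c1cc(OCc3ccccc3)c(OCc3ccccc3)c(OCc3ccccc3)c1)[C@@H](O)[C@H]2OCCOCC | intermediate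
20 | 3-O-acetyl-8-bromo-4β-(2-ethoxyethoxy)-5,7,3',4',5'-penta-O-benzyl-(+)-gallocatechin | c1ccccc1COc1cc(OCc3ccccc3)c2c(c1Br)O[C@H](c1cc(OCc3ccccc3)c(OCc3ccccc3)c(OCc3ccccc3)c1)[C@@H](OC(C)=O)[C@H]2OCCOCC | intermediate
21 | 3-O-acetyl-8-bromo-penta-O-benzylgallocatechin-(4α→8)-3-O-acetyl-tetra-O-benzylcatechin-(4β→8)-(3-O-acetyl-tetra-O-benzyl-ent-catechin) | c1ccccc1COc1cc(OCc3ccccc3)c2c(c1Br)O[C@H](c1cc(OCc3ccccc3)c(OCc3ccccc3)c(OCc3ccccc3)c1)[C@@H](OC(C)=O)[C@@H]2c1c(OCc3ccccc3)cc(OCc3ccccc3)c2c1O[C@H](c1ccc(OCc3ccccc3)c(OCc3ccccc3)c1)[C@@H](OC(C)=O)[C@H]2c1c(OCc3ccccc3)cc(OCc3ccccc3)c2c1O[C@@H](c1ccc(OCc3ccccc3)c(OCc3ccccc3)c1)[C@H](OC(C)=O)C2 | intermediate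
22 | 8-bromo-penta-O-benzylgallocatechin-(4α→8)-tetra-O-benzylcatechin-(4β→8)-tetra-O-benzyl-ent-catechin (three free 3-OH) | c1ccccc1COc1cc(OCc3ccccc3)c2c(c1Br)O[C@H](c1cc(OCc3ccccc3)c(OCc3ccccc3)c(OCc3ccccc3)c1)[C@@H](O)[C@@H]2c1c(OCc3ccccc3)cc(OCc3ccccc3)c2c1O[C@H](c1ccc(OCc3ccccc3)c(OCc3ccccc3)c1)[C@@H](O)[C@H]2c1c(OCc3ccccc3)cc(OCc3ccccc3)c2c1O[C@@H](c1ccc(OCc3ccccc3)c(OCc3ccccc3)c1)[C@H](O)C2 | intermediate
23 | (+)-gallocatechin-(4α→8)-(+)-catechin-(4β→8)-(−)-catechin; upper 2R,3S,4S, middle 2R,3S,4S, terminal 2S,3R | Oc1cc(O)c2c(c1)O[C@H](c1cc(O)c(O)c(O)c1)[C@@H](O)[C@@H]2c1c(O)cc(O)c2c1O[C@H](c1ccc(O)c(O)c1)[C@@H](O)[C@H]2c1c(O)cc(O)c2c1O[C@@H](c1ccc(O)c(O)c1)[C@H](O)C2 | target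

**Step count and risks**

Total step count: 18. Longest linear sequence: 11 steps (steps 1–6, 10, 11, 16, 17, 18, from (−)-epicatechin).

Steps most likely to fail:

1. Step 10. The enol ester may be too weak a nucleophile, so that the benzylic cation is consumed by Friedel–Crafts alkylation of ring A carbons of other molecules or by methide dimerisation. The catalyst may also give poor facial selection next to the bulky chiral flavanyl group, and acetyl transfer from 12 to the phenol could shut the methide pathway down. The fallback uses known chemistry, sets out from 3 and returns at 14. Commercial (−)-catechin is benzylated on its four phenols (BnBr, K2CO3, DMF) to 5,7,3',4'-tetra-O-benzyl-(−)-catechin F1 and acetylated (Ac2O, pyridine) to 3-O-acetyl-5,7,3',4'-tetra-O-benzyl-(−)-catechin F2. F2 in excess is coupled with 3 (TMSOTf, CH2Cl2, −78 °C), which should give 5,7,3',4'-tetra-O-benzylepicatechin-(4β→8)-(3-O-acetyl-5,7,3',4'-tetra-O-benzyl-ent-catechin) F3. Dess–Martin oxidation of its free 3α-OH gives the middle-unit 3-ketone F4, and NaBH4/CeCl3·7H2O reduction from the α face gives 14.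

2. Step 6. Hydride may be delivered from the β face through a phenoxy-borohydride formed at the neighbouring phenol, the ketone may epimerise at C2 or C4 by enolisation, or the salicyl alcohol may be over-reduced through its quinone methide. The fallback sets out from 6 and returns at 8, with the phenol masked so that hydride delivery can only be intermolecular. Compound 6 is O-allylated (allyl bromide, K2CO3, DMF) to 4β-[2-allyloxy-3-formyl-4,6-bis(benzyloxy)phenyl]-5,7,3',4'-tetra-O-benzyl-(−)-epicatechin F5 and oxidised with Dess–Martin periodinane to the corresponding 3-ketone F6. NaBH4/CeCl3·7H2O reduction gives 4β-[2-allyloxy-3-(hydroxymethyl)-4,6-bis(benzyloxy)phenyl]-5,7,3',4'-tetra-O-benzyl-(+)-catechin F7, and the allyl group is removed with Pd(PPh3)4 and morpholine in THF to give 8.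

3. Step 3. The cation may attack the phenol carbon para to the hydroxyl group (between the two benzyloxy groups) or the phenol oxygen, or the product may be alkylated a second time. The fallback sets out from 3 and returns at 6; it uses a nucleophile in which a temporary dioxinone ring already holds the oxygen and the carbon of the future pyran ring on neighbouring arene positions. Commercial 5,7-dihydroxy-2,2-dimethyl-4H-1,3-benzodioxin-4-one is dibenzylated (BnBr, K2CO3, DMF, 60 °C) to 5,7-bis(benzyloxy)-2,2-dimethyl-4H-1,3-benzodioxin-4-one F8. F8 in large excess is alkylated by 3 (TMSOTf, CH2Cl2, slow addition of 3) at its C8, the position flanked by the ring oxygen and one OBn, to give the 4β-(benzodioxinon-8-yl)epicatechin adduct F9. LiAlH4 in THF opens the acetonide ester to 4β-[2-hydroxy-3-(hydroxymethyl)-4,6-bis(benzyloxy)phenyl]-5,7,3',4'-tetra-O-benzyl-(−)-epicatechin F10, and MnO2 in CH2Cl2 oxidises only the benzylic alcohol to give 6.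

Further compounds
F1 | step 10 | 5,7,3',4'-tetra-O-benzyl-(−)-catechin | c1ccccc1COc1cc(OCc3ccccc3)c2c(c1)O[C@@H](c1ccc(OCc3ccccc3)c(OCc3ccccc3)c1)[C@H](O)C2
F2 | step 10 | 3-O-acetyl-5,7,3',4'-tetra-O-benzyl-(−)-catechin | c1ccccc1COc1cc(OCc3ccccc3)c2c(c1)O[C@@H](c1ccc(OCc3ccccc3)c(OCc3ccccc3)c1)[C@H](OC(C)=O)C2
F3 | step 10 | 5,7,3',4'-tetra-O-benzylepicatechin-(4β→8)-(3-O-acetyl-5,7,3',4'-tetra-O-benzyl-ent-catechin) | c1ccccc1COc1cc(OCc3ccccc3)c2c(c1)O[C@H](c1ccc(OCc3ccccc3)c(OCc3ccccc3)c1)[C@H](O)[C@H]2c1c(OCc3ccccc3)cc(OCc3ccccc3)c2c1O[C@@H](c1ccc(OCc3ccccc3)c(OCc3ccccc3)c1)[C@H](OC(C)=O)C2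
F4 | step 10 | middle-unit 3-ketone of F3 (2α-aryl, 4β-aryl) | c1ccccc1COc1cc(OCc3ccccc3)c2c(c1)O[C@H](c1ccc(OCc3ccccc3)c(OCc3ccccc3)c1)C(=O)[C@H]2c1c(OCc3ccccc3)cc(OCc3ccccc3)c2c1O[C@@H](c1ccc(OCc3ccccc3)c(OCc3ccccc3)c1)[C@H](OC(C)=O)C2
F5 | step 6 | 4β-[2-allyloxy-3-formyl-4,6-bis(benzyloxy)phenyl]-5,7,3',4'-tetra-O-benzyl-(−)-epicatechin | c1ccccc1COc1cc(OCc3ccccc3)c2c(c1)O[C@H](c1ccc(OCc3ccccc3)c(OCc3ccccc3)c1)[C@H](O)[C@H]2c1c(OCc3ccccc3)cc(OCc3ccccc3)c(C=O)c1OCC=C
F6 | step 6 | 5,7-bis(benzyloxy)-2α-[3,4-bis(benzyloxy)phenyl]-4β-[2-allyloxy-3-formyl-4,6-bis(benzyloxy)phenyl]chroman-3-one | c1ccccc1COc1cc(OCc3ccccc3)c2c(c1)O[C@H](c1ccc(OCc3ccccc3)c(OCc3ccccc3)c1)C(=O)[C@H]2c1c(OCc3ccccc3)cc(OCc3ccccc3)c(C=O)c1OCC=C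
F7 | step 6 | 4β-[2-allyloxy-3-(hydroxymethyl)-4,6-bis(benzyloxy)phenyl]-5,7,3',4'-tetra-O-benzyl-(+)-catechin | c1ccccc1COc1cc(OCc3ccccc3)c2c(c1)O[C@H](c1ccc(OCc3ccccc3)c(OCc3ccccc3)c1)[C@@H](O)[C@H]2c1c(OCc3ccccc3)cc(OCc3ccccc3)c(CO)c1OCC=C
F8 | step 3 | 5,7-bis(benzyloxy)-2,2-dimethyl-4H-1,3-benzodioxin-4-one | CC1(C)OC(=O)c2c(OCc3ccccc3)cc(OCc3ccccc3)cc2O1
F9 | step 3 | 4β-[5,7-bis(benzyloxy)-2,2-dimethyl-4-oxo-4H-1,3-benzodioxin-8-yl]-5,7,3',4'-tetra-O-benzyl-(−)-epicatechin | c1ccccc1COc1cc(OCc3ccccc3)c2c(c1)O[C@H](c1ccc(OCc3ccccc3)c(OCc3ccccc3)c1)[C@H](O)[C@H]2c1c(OCc3ccccc3)cc(OCc3ccccc3)c2c1OC(C)(C)OC2=O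
F10 | step 3 | 4β-[2-hydroxy-3-(hydroxymethyl)-4,6-bis(benzyloxy)phenyl]-5,7,3',4'-tetra-O-benzyl-(−)-epicatechin | c1ccccc1COc1cc(OCc3ccccc3)c2c(c1)O[C@H](c1ccc(OCc3ccccc3)c(OCc3ccccc3)c1)[C@H](O)[C@H]2c1c(OCc3ccccc3)cc(OCc3ccccc3)c(CO)c1O
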